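**Target:** CNP0382475.0 = geraldol 3,7,4'-tris(hydrogen sulfate), COc1cc(-c2oc3cc(OS(=O)(=O)O)ccc3c(=O)c2OS(=O)(=O)O)ccc1OS(=O)(=O)O. Flavone numbering (O1, C2–C8a, primed numbers for ring B) is used throughout.

## Structural features

The target 15 is the tris(hydrogen sulfate) of a flavonol: a benzene ring (ring A) fused to a 4-pyranone (ring C), with a 3-methoxy-4-oxygenated phenyl ring (ring B) attached through the C2–C1' bond. Oxygen sits at C7 of ring A, at C3 (enolic) and C4 (carbonyl) of ring C, and at C3' (methyl ether) and C4' of ring B; O3, O7 and O4' each carry an SO3H group. The molecule is flat and has no stereocentre, so the stereocentres that appear on the way (C2, C3, C4) need no control, only a later step that erases them. The fragile groups are the three sulfate monoesters (two aryl, one enol): they are acid-labile, make the compound a strong triacid that cannot be chromatographed on silica, and must therefore be installed last on the free triol. The carbon skeleton is modest; the real difficulty is to close ring C with the right oxygen pattern (oxygen on C7 only, C3–OH next to C4=O), to raise C3 and C4 to their oxidation levels beside electron-rich arenes, and to sulfate the hydrogen-bonded 3-OH completely. The key step uses the fact that O1–C8a–C4a–C4–C3–C2 of ring C is a 1-oxatriene once ring A is written as an ortho-quinone methide (O1=C8a, C4a=C4) bearing a C3=C2 alkene. O1 and the benzylic C2 are the termini of this oxatriene, and a six-electron electrocyclization joins them while ring A regains its aromaticity. The oxatriene comes from a phenol (O1, C8a, C4a) and an enal (C4, C3, C2); an alkoxy group on the α-carbon of the enal brings C3 in at the correct oxidation level and leaves C4 as the only carbon still to be oxidised.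

## Logic of the disconnections

**15 ⇒ 13.** The three O–S bonds at O3, O7 and O4' are cut, with 14 as the salt form that precedes 15. They go first because sulfate monoesters survive neither acid nor silica and would interfere with every oxidation and hydrogenation. The gain is a neutral triol in place of a triacid. The forward step must sulfate all three hydroxyls, the chelated one on C3 included, without C-sulfonation, and must end with a cold proton exchange.

**13 ⇒ 12.** The two benzylic O–C bonds at O7 and O4' are cut, which in the forward sense means two benzyl ethers are carried as protecting groups. The phenols have to be masked during the condensation and the oxidations; benzyl ethers tolerate weak acid, dioxirane and periodinane and leave under neutral conditions. The gain is that every earlier intermediate is non-polar and can be chromatographed. The demand is a hydrogenolysis that spares the C2=C3 bond and the C4 carbonyl of the pyranone.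

**12 ⇒ 10.** No skeletal bond is cut. The C4 carbonyl is taken back to a secondary alcohol and the C2=C3 enol to a C3 ketone with sp3 C2, because 12 is the aromatic enol tautomer of the 3,4-dione 11, and 11 is the oxidation product of the α-ketol 10. This replaces the construction of a 3-hydroxy-4-pyranone by an ordinary alcohol oxidation. The forward step needs an oxidant that acts on the benzylic carbinol and leaves the enol and the electron-rich rings of the product alone.

**10 ⇒ 8.** The C4–O bond is cut and the C3 carbonyl is returned to its benzyl enol ether, by way of 9. The C3=C4 enol ether is the most electron-rich π bond of 8, so an electrophilic oxygen donor should attack only there; hydrolysis of the epoxy ether then leaves oxygen on C4 and releases the benzyl group from O3. The gain is the loss of one oxygen and two stereocentres, back to a flat enol ether. The demand is chemoselectivity for the enol ether over benzylic C–H bonds and arenes, and a near-neutral hydrolysis.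

**8 ⇒ 4 + 5.** The O1–C2 bond is cut by retro-electrocyclization to 7, then the C4a=C4 bond by retro-condensation through 6. This is the strategic cut: ring C disappears and the ring A unit 5 is separated from a three-carbon unit, 4, that carries ring B and the C3 oxygen. The forward step must make the phenol react at carbon, ortho to its hydroxyl and para to its ether oxygen, with the formyl group of 4 and not by conjugate addition. It must also give 7 with a geometry that allows closure; the C2 stereocentre needs no control.

**4 ⇒ 1 + 2.** The Cα=Cβ double bond (the later C3–C2 bond) is cut by retro-aldol condensation through 3. Only 2 can enolise and 1 has no α-hydrogen, so the polarity is unambiguous, and both are purchasable. The forward step must suppress self-condensation of 2 and give the alkene isomer with the aryl group trans to the formyl group, which is the thermodynamic one.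

## Other disconnections considered

**Alternative 1:** Cut C4a–C5 and C8–C8a, so that ring A is made last on a monocyclic pyranone that already holds rings B and C.
- Forward key step: 3-(benzyloxy)-2-[4-(benzyloxy)-3-methoxyphenyl]-5-bromo-4H-pyran-4-one A1 acts as dienophile at C5=C6 toward (E)-1-methoxy-3-(trimethylsilyloxy)buta-1,3-diene A2. The cycloadduct loses its bromine and its methoxy group by twofold elimination and, after cleavage of the silyl ether, is 3-(benzyloxy)-2-[4-(benzyloxy)-3-methoxyphenyl]-7-hydroxy-4H-chromen-4-one A3.
- In its favour: the usual orientation (the nucleophilic CH2 terminus of A2 to C6, the β-carbon of the enone) puts the new oxygen on C7 as required. C3 and C4 of A3 are already at their final oxidation levels, so A3 needs only hydrogenolysis to 13 and sulfation. That is two steps after the key step against four in the chosen plan, and on this point the alternative is the better one. No stereocentre is made and discarded.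
- Against it here: C5=C6 of a 4-pyranone is the alkene of a vinylogous ester, donor-substituted at C6, and one bromine activates it far less than the acyl, cyano or nitro groups that normally make such bonds react with A2. Forcing conditions would be at odds with the thermal lability of A2. A1 also has no short synthesis: a 2-aryl-3-alkoxy-4-pyranone must be assembled and brominated selectively at C5, whereas 4 takes one step.
- Comparison: both key steps are pericyclic and both are driven by aromatization of ring A. Structurally the alternative has the better endgame. Mechanistically its key step is at least as uncertain as the chosen one, and the overall sequence is expected to be longer.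

**Alternative 2:** Cut C4a–C4, C4–C3 and O1–C2, with C4 as a one-carbon unit.
- Forward key step: 5-(benzyloxy)-2-iodophenol A4, carbon monoxide A5 and 1-(benzyloxy)-4-ethynyl-2-methoxybenzene A6 are joined by palladium-catalysed carbonylative coupling in a secondary amine. Oxidative addition, insertion of A5 and alkynylation give an ortho-hydroxyaryl alkynone, and amine-mediated 6-endo oxa-Michael closure gives 7-(benzyloxy)-2-[4-(benzyloxy)-3-methoxyphenyl]-4H-chromen-4-one A7.
- In its favour: three bonds and ring C are made in one operation, C4 arrives as the ketone, and no stereocentre is created. This reaction type is well established for 2-iodophenols and aryl acetylenes, so on precedent the alternative is the better one.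
- Against it here: A7 has no oxygen on C3. A separate C3 hydroxylation (metalation, borylation and oxidation, or epoxidation of C2=C3 and rearrangement) is needed to reach 12, so O3 is introduced late where the chosen plan introduces O4 late. The 5-exo closure to an aurone competes with the 6-endo closure. Direct iodination of 5 is expected to favour the position para to the hydroxyl, so A4 would better come from 4-iodoresorcinol by selective benzylation. A5 is a toxic gas.
- Comparison: A4 takes one or two steps and A6 one step from 1; the key step, the C3 hydroxylation and steps 5 and 6 of the chosen plan follow. That is six or seven operations, equal to the chosen plan, with a more convergent and better documented key step but without use of the oxygen that the chosen plan places on C3 from the start.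

**Alternative 3:** Cut C3–C4, leaving both carbons as aldehydes tethered through O1–C2.
- Forward key step: controlled-potential cathodic reduction of 4-(benzyloxy)-2-{1-[4-(benzyloxy)-3-methoxyphenyl]-2-oxoethoxy}benzaldehyde A8. The aromatic aldehyde is reduced first to a ketyl at C4, which adds to the aliphatic formyl carbon C3 in a 6-exo closure. Further uptake of an electron and protons gives rac-(2R,3S,4S)-7-(benzyloxy)-2-[4-(benzyloxy)-3-methoxyphenyl]chromane-3,4-diol A9 (2,3-trans-3,4-cis).
- In its favour: no stoichiometric reductant is needed. A9 carries both O3 and O4, so one double oxidation to 11 and enolization would give 12. On the placement of oxygen this alternative is better than the chosen plan, which must add O4 afterwards.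
- Against it here: three stereocentres are set only to be erased. A8 is an α-aryl-α-aryloxy acetaldehyde, readily enolized and hydrated, and needs about four steps from a salicylaldehyde and an α-halo arylacetic ester. Intermolecular pinacol coupling and plain reduction of the aromatic aldehyde compete with the closure, and a divided cell with potential control is required.
- Comparison: the radical-anion closure is mechanistically sound and structurally attractive. The fragile precursor and the longer overall sequence (about eight operations) make it less economical than the chosen plan.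

Key step: step 2

**Remarks on the chemistry.**
- Compounds 1, 2 and 5 are bought.
- The benzyl group on the α-oxygen of 4 is a sacrificial group: it leaves as benzyl alcohol in step 3.
- The enal geometry (aryl trans to formyl, hence Z) and the 7-oxygenation that follows from attack para to the ether oxygen of 5 agree with the target; no structure needed correction.
- The target is written as the free tris(hydrogen sulfate), so step 6 ends with a proton-form ion exchange of the first-formed pyridinium salt 14.

## Route

**Step 1**
Reactants: 1 4-(benzyloxy)-3-methoxybenzaldehyde; 2 2-(benzyloxy)acetaldehyde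
Product: 4 (Z)-2-(benzyloxy)-3-[4-(benzyloxy)-3-methoxyphenyl]acrylaldehyde, via aldol adduct 3 (not isolated)
Conditions: 1 (1.5 equiv), NaOH (0.5 equiv), MeOH/H2O, 0 °C; 2 (1.0 equiv) added over 4 h; then rt
Reagents that add atoms: none
Why: Crossed aldol condensation of the Claisen–Schmidt type: only 2 can form an enolate, 1 has no α-hydrogen and is kept in excess while 2 is fed slowly and is largely masked as its hemiacetal, so 3 forms and dehydrates by E1cB elimination. The alkene is set under thermodynamic control with the aryl group trans to the formyl group, which is the Z descriptor because the benzyloxy oxygen outranks the formyl carbon.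

**Step 2**
Reactants: 5 3-(benzyloxy)phenol; 4 (Z)-2-(benzyloxy)-3-[4-(benzyloxy)-3-methoxyphenyl]acrylaldehyde
Product: 8 3,7-bis(benzyloxy)-2-[4-(benzyloxy)-3-methoxyphenyl]-2H-chromene (racemic), via benzodioxaborin 6 (not isolated), via ortho-quinone methide 7 (not isolated)
Conditions: 4 (1.1 equiv), PhB(OH)2 (1.1 equiv), EtCO2H (0.3 equiv), toluene, reflux, Dean–Stark, 16–24 h; aq. NaHCO3; SiO2 deactivated with Et3N
Reagents that add atoms: none
Why: Proposed new method: 2-alkoxy enals have not been used in this annulation, the closest known reaction type being the phenylboronic-acid-mediated ortho-condensation of phenols with 3-alkyl- or 3-aryl-substituted enals to 2H-chromenes. Mechanistically, 5 and PhB(OH)2 form an aryloxyboronate that binds the formyl oxygen of 4 and delivers the ring carbon ortho to the hydroxyl to the carbonyl carbon (a templated hydroxyalkylation that forms C4–C4a), and the new alkoxide closes the cyclic boronate 6. Acid-assisted thermal loss of the boron–oxygen bridge from 6 (as the boroxine) gives the ortho-quinone methide 7, in which O1=C8a–C4a=C4–C3=C2 is a 1-oxatriene with the aryl group pointing outward because of the Z geometry of 4. Ring C then closes by a thermal disrotatory six-electron oxa-electrocyclization that forms O1–C2 and is driven by the return of aromaticity to ring A. The single new stereocentre, C2, is formed without any controlling element and is racemic, which is acceptable because C2 becomes sp2 again in step 4. The α-benzyloxy group is cross-conjugated and inductively withdrawing toward the carbonyl, so the 1,2-addition should be no slower than with cinnamaldehyde, and it ends on C3 as the enol ether that later directs oxidation to C4. The step needs C- over O-attack and attack at the ortho carbon para to the benzyloxy group, not at the one between the two oxygens: the boron tether enforces ortho C-attack, and the flanked position, although electronically activated, is the more hindered. Only catalytic acid and azeotropic removal of water are used because 8 is an acid-labile enol ether.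

**Step 3**
Reactants: 8 3,7-bis(benzyloxy)-2-[4-(benzyloxy)-3-methoxyphenyl]-2H-chromene
Product: 10 7-(benzyloxy)-2-[4-(benzyloxy)-3-methoxyphenyl]-4-hydroxychroman-3-one (racemic; diastereomer mixture), via epoxy ether 9 (not isolated)
Conditions: DMDO (1.1 equiv, ca. 0.07 M in acetone), CH2Cl2, −78 → −20 °C; then THF/aq. NaH2PO4–Na2HPO4 buffer (pH 7), 0 °C → rt; crude product used directly
Reagents that add atoms: dimethyldioxirane, CC1(C)OO1; water, O
Why: Dioxirane epoxidation of an electron-rich enol ether, the counterpart of a Rubottom oxidation; the C3=C4 bond, activated by the benzyloxy group and by ring A, is far more nucleophilic than any arene or benzylic C–H bond. The epoxy ether 9 opens in buffered water to a hemiketal that loses benzyl alcohol, leaving the C3 ketone and the C4 hydroxyl. The new stereocentres are irrelevant because step 4 erases them, and an acyloin shift of the ketol would lead to the same product in step 4.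

**Step 4**
Reactants: 10 7-(benzyloxy)-2-[4-(benzyloxy)-3-methoxyphenyl]-4-hydroxychroman-3-one
Product: 12 7-(benzyloxy)-2-[4-(benzyloxy)-3-methoxyphenyl]-3-hydroxy-4H-chromen-4-one, via chromane-3,4-dione 11 (not isolated)
Conditions: Dess–Martin periodinane (1.2 equiv), NaHCO3 (5 equiv), CH2Cl2, 0 °C → rt; aq. Na2S2O3/NaHCO3
Reagents that add atoms: none
Why: Dess–Martin oxidation of a secondary benzylic α-hydroxy ketone to the 1,2-dione 11. The C2–H of 11, flanked by O1, the aryl group and the C3 carbonyl, shifts to oxygen because the resulting 3-hydroxy-4-pyranone is aromatic and conjugated with rings A and B; this erases the stereocentres at C2 and C4. The buffer keeps the medium non-acidic and the small excess of oxidant protects the enol of 12.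

**Step 5**
Reactants: 12 7-(benzyloxy)-2-[4-(benzyloxy)-3-methoxyphenyl]-3-hydroxy-4H-chromen-4-one
Product: 13 3,7-dihydroxy-2-(4-hydroxy-3-methoxyphenyl)-4H-chromen-4-one (geraldol)
Conditions: H2 (1 atm), 10 % Pd/C, THF/MeOH, rt
Reagents that add atoms: none
Why: Hydrogenolysis of two aryl benzyl ethers over zerovalent palladium on carbon. The tetrasubstituted C2=C3 bond is part of the aromatic 4-pyranone and, like the vinylogous-ester carbonyl, should not be reduced at atmospheric pressure.

**Step 6**
Reactants: 13 3,7-dihydroxy-2-(4-hydroxy-3-methoxyphenyl)-4H-chromen-4-one
Product: 15 2-[3-methoxy-4-(sulfooxy)phenyl]-4-oxo-4H-chromene-3,7-diyl bis(hydrogen sulfate), via tris(pyridinium) trisulfate 14 (not isolated)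
Conditions: SO3·pyridine (15 equiv), pyridine/DMF, 60 °C, 12 h; H2O; C18 desalting (H2O, then MeOH/H2O); sulfonic acid resin (H+ form), H2O, 0 °C; freeze-drying
Reagents that add atoms: sulfur trioxide–pyridine complex, O=S(=O)([O-])[n+]1ccccc1
Why: O-Sulfonation of the two phenols and of the enolic 3-OH by an amine–sulfur trioxide complex, a reagent too mild for C-sulfonation; the large excess and warming are meant to drive the hydrogen-bonded 3-OH to completion. Inorganic sulfate is removed on C18 before the cold exchange of pyridinium for protons, so that the free triacid is not exposed to sulfuric acid.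

## Compound list

1 | 4-(benzyloxy)-3-methoxybenzaldehyde (O-benzylvanillin) | COc1cc(C=O)ccc1OCc1ccccc1 | starting material
2 | 2-(benzyloxy)acetaldehyde | O=CCOCc1ccccc1 | starting material
3 | 2-(benzyloxy)-3-[4-(benzyloxy)-3-methoxyphenyl]-3-hydroxypropanal (aldol adduct; diastereomer mixture; not isolated) | COc1cc(C(O)C(OCc2ccccc2)C=O)ccc1OCc1ccccc1 | intermediate
4 | (Z)-2-(benzyloxy)-3-[4-(benzyloxy)-3-methoxyphenyl]acrylaldehyde | O=C/C(OCc1ccccc1)=C/c1ccc(OCc2ccccc2)c(OC)c1 | intermediate
5 | 3-(benzyloxy)phenol | Oc1cccc(OCc2ccccc2)c1 | starting material
6 | 7-(benzyloxy)-4-{(Z)-1-(benzyloxy)-2-[4-(benzyloxy)-3-methoxyphenyl]ethenyl}-2-phenyl-4H-1,3,2-benzodioxaborinine (racemic; not isolated) | c1ccccc1B1OC(/C(OCc2ccccc2)=C/c2ccc(OCc3ccccc3)c(OC)c2)c2ccc(OCc3ccccc3)cc2O1 | intermediate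
7 | (6Z)-3-(benzyloxy)-6-{(2Z)-2-(benzyloxy)-3-[4-(benzyloxy)-3-methoxyphenyl]prop-2-en-1-ylidene}cyclohexa-2,4-dien-1-one (ortho-quinone methide; not isolated) | O=C1C=C(OCc2ccccc2)C=C/C1=C/C(OCc1ccccc1)=C/c1ccc(OCc2ccccc2)c(OC)c1 | intermediate
8 | 3,7-bis(benzyloxy)-2-[4-(benzyloxy)-3-methoxyphenyl]-2H-chromene (racemic) | COc1cc(C2Oc3cc(OCc4ccccc4)ccc3C=C2OCc2ccccc2)ccc1OCc1ccccc1 | intermediate
9 | 3,7-bis(benzyloxy)-2-[4-(benzyloxy)-3-methoxyphenyl]-3,4-epoxychromane (racemic; epoxide expected mainly trans to the aryl group; not isolated) | COc1cc(C2Oc3cc(OCc4ccccc4)ccc3C3OC23OCc2ccccc2)ccc1OCc1ccccc1 | intermediate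
10 | 7-(benzyloxy)-2-[4-(benzyloxy)-3-methoxyphenyl]-4-hydroxychroman-3-one (racemic; diastereomer mixture) | COc1cc(C2Oc3cc(OCc4ccccc4)ccc3C(O)C2=O)ccc1OCc1ccccc1 | intermediate
11 | 7-(benzyloxy)-2-[4-(benzyloxy)-3-methoxyphenyl]chromane-3,4-dione (racemic; not isolated) | COc1cc(C2Oc3cc(OCc4ccccc4)ccc3C(=O)C2=O)ccc1OCc1ccccc1 | intermediate
12 | 7-(benzyloxy)-2-[4-(benzyloxy)-3-methoxyphenyl]-3-hydroxy-4H-chromen-4-one | COc1cc(-c2oc3cc(OCc4ccccc4)ccc3c(=O)c2O)ccc1OCc1ccccc1 | intermediate
13 | 3,7-dihydroxy-2-(4-hydroxy-3-methoxyphenyl)-4H-chromen-4-one (geraldol) | COc1cc(-c2oc3cc(O)ccc3c(=O)c2O)ccc1O | intermediate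
14 | tris(pyridinium) 2-(3-methoxy-4-sulfonatooxyphenyl)-4-oxo-4H-chromene-3,7-diyl bis(sulfate) (not isolated) | COc1cc(-c2oc3cc(OS(=O)(=O)[O-])ccc3c(=O)c2OS(=O)(=O)[O-])ccc1OS(=O)(=O)[O-].c1cc[nH+]cc1.c1cc[nH+]cc1.c1cc[nH+]cc1 | intermediate
15 | 2-[3-methoxy-4-(sulfooxy)phenyl]-4-oxo-4H-chromene-3,7-diyl bis(hydrogen sulfate) (CNP0382475.0) | COc1cc(-c2oc3cc(OS(=O)(=O)O)ccc3c(=O)c2OS(=O)(=O)O)ccc1OS(=O)(=O)O | target

## Step count and least certain steps

Total step count: 6. Longest linear sequence: 6 steps (from 1 or 2 to 15); 5 enters in step 2.

**Step 2 (key step, proposed new method).** The most likely failure is that the cyclic boronate 6 forms but does not fragment cleanly. The other is that the acid needed for fragmentation protonates the enol ether of 8, so that the product is hydrolysed or captures a second molecule of 5 at C4. Both follow from the product being an enol ether conjugated to an electron-rich ring, which is more acid-sensitive than the chromenes this annulation normally delivers. Leakage of the condensation to the ortho carbon between the two oxygens is a smaller concern.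

The fallback uses known chemistry, sets out from 1 and comes back at 12, so steps 3 and 4 are bypassed as well. Claisen–Schmidt condensation (KOH, EtOH, rt) of 1 with purchased 1-[4-(benzyloxy)-2-hydroxyphenyl]ethanone F1 gives the chalcone (E)-1-[4-(benzyloxy)-2-hydroxyphenyl]-3-[4-(benzyloxy)-3-methoxyphenyl]prop-2-en-1-one F2. Algar–Flynn–Oyamada oxidative cyclization of F2 (H2O2, NaOH, MeOH/THF, 0 °C → rt) then gives 12; the absence of a substituent at C6' of F2 favours the flavonol over the aurone.

**Step 1.** Self-condensation of 2 may outrun the crossed reaction, because 2 is both the only enolisable partner and the more electrophilic aldehyde, while 1 is deactivated by its two ether oxygens.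

The fallback sets out from 2 and comes back at 3 and 4 by a directed aldol condensation, in which the carbonyl of 2 is masked while its α-carbon acts as the nucleophile. Condensation of 2 with cyclohexylamine (MgSO4, Et2O, 0 °C) gives the imine N-[2-(benzyloxy)ethylidene]cyclohexanamine F3. Deprotonation with LiN(i-Pr)2 (THF, −78 °C) and addition of 1 give 2-(benzyloxy)-1-[4-(benzyloxy)-3-methoxyphenyl]-3-(cyclohexylimino)propan-1-ol F4. Aqueous oxalic acid hydrolyses F4 to 3, which dehydrates to 4 on warming.

**Step 3.** Three processes may interfere:
- over-oxidation by the dioxirane at benzylic C–H bonds once the enol ether is consumed;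
- semipinacol ring contraction of the epoxy ether instead of hydrolysis;
- acid-triggered dehydration of the ketol toward the 3-hydroxyflavylium manifold, since 10 is at the oxidation level of a flavylium pseudobase.

The fallback sets out from 8 and comes back at 12, skipping step 4. N-Bromosuccinimide in THF/H2O at −20 °C brominates the enol ether at C4, and the C3 hemiketal collapses to the α-bromo ketone 7-(benzyloxy)-2-[4-(benzyloxy)-3-methoxyphenyl]-4-bromochroman-3-one F5. Kornblum oxidation of F5 (DMSO, NaHCO3, rt → 50 °C) gives the dione 11, which enolizes to 12.

**Step 6.** Sulfation may stop short at the hydrogen-bonded 3-OH, and sulfate may be lost by acid hydrolysis when the free triacid is concentrated; neither can be corrected by chromatography on silica.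

The fallback sets out from 13 and comes back at 15 through neutral, protected sulfate diesters. 2,2,2-Trichloroethyl chlorosulfate (Et3N, DMAP, THF, 0 °C → rt) gives 2-{3-methoxy-4-[(2,2,2-trichloroethoxy)sulfonyloxy]phenyl}-4-oxo-4H-chromene-3,7-diyl bis(2,2,2-trichloroethyl) bis(sulfate) F6. F6 can be purified on silica and checked for complete sulfation. Reductive unmasking (Zn, HCO2NH4, MeOH, rt) gives tris(ammonium) 2-(3-methoxy-4-sulfonatooxyphenyl)-4-oxo-4H-chromene-3,7-diyl bis(sulfate) F7. Cold exchange on a sulfonic acid resin (H+ form) then gives 15.

## Further compounds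

F1 | step 2 | 1-[4-(benzyloxy)-2-hydroxyphenyl]ethanone (purchased) | CC(=O)c1ccc(OCc2ccccc2)cc1O
F2 | step 2 | (E)-1-[4-(benzyloxy)-2-hydroxyphenyl]-3-[4-(benzyloxy)-3-methoxyphenyl]prop-2-en-1-one | COc1cc(/C=C/C(=O)c2ccc(OCc3ccccc3)cc2O)ccc1OCc1ccccc1
F3 | step 1 | N-[2-(benzyloxy)ethylidene]cyclohexanamine | C(COCc1ccccc1)=NC1CCCCC1
F4 | step 1 | 2-(benzyloxy)-1-[4-(benzyloxy)-3-methoxyphenyl]-3-(cyclohexylimino)propan-1-ol (diastereomer mixture) | COc1cc(C(O)C(OCc2ccccc2)C=NC2CCCCC2)ccc1OCc1ccccc1
F5 | step 3 | 7-(benzyloxy)-2-[4-(benzyloxy)-3-methoxyphenyl]-4-bromochroman-3-one (racemic; diastereomer mixture) | COc1cc(C2Oc3cc(OCc4ccccc4)ccc3C(Br)C2=O)ccc1OCc1ccccc1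
F6 | step 6 | 2-{3-methoxy-4-[(2,2,2-trichloroethoxy)sulfonyloxy]phenyl}-4-oxo-4H-chromene-3,7-diyl bis(2,2,2-trichloroethyl) bis(sulfate) | COc1cc(-c2oc3cc(OS(=O)(=O)OCC(Cl)(Cl)Cl)ccc3c(=O)c2OS(=O)(=O)OCC(Cl)(Cl)Cl)ccc1OS(=O)(=O)OCC(Cl)(Cl)Cl
F7 | step 6 | tris(ammonium) 2-(3-methoxy-4-sulfonatooxyphenyl)-4-oxo-4H-chromene-3,7-diyl bis(sulfate) | COc1cc(-c2oc3cc(OS(=O)(=O)[O-])ccc3c(=O)c2OS(=O)(=O)[O-])ccc1OS(=O)(=O)[O-].[NH4+].[NH4+].[NH4+]
A1 | alternative 1 | 3-(benzyloxy)-2-[4-(benzyloxy)-3-methoxyphenyl]-5-bromo-4H-pyran-4-one | COc1cc(-c2occ(Br)c(=O)c2OCc2ccccc2)ccc1OCc1ccccc1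
A2 | alternative 1 | (E)-1-methoxy-3-(trimethylsilyloxy)buta-1,3-diene | CO/C=C/C(=C)O[Si](C)(C)C
A3 | alternative 1 | 3-(benzyloxy)-2-[4-(benzyloxy)-3-methoxyphenyl]-7-hydroxy-4H-chromen-4-one | COc1cc(-c2oc3cc(O)ccc3c(=O)c2OCc2ccccc2)ccc1OCc1ccccc1
A4 | alternative 2 | 5-(benzyloxy)-2-iodophenol | Oc1cc(OCc2ccccc2)ccc1I
A5 | alternative 2 | carbon monoxide | [C-]#[O+]
A6 | alternative 2 | 1-(benzyloxy)-4-ethynyl-2-methoxybenzene | C#Cc1ccc(OCc2ccccc2)c(OC)c1
A7 | alternative 2 | 7-(benzyloxy)-2-[4-(benzyloxy)-3-methoxyphenyl]-4H-chromen-4-one | COc1cc(-c2cc(=O)c3ccc(OCc4ccccc4)cc3o2)ccc1OCc1ccccc1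
A8 | alternative 3 | 4-(benzyloxy)-2-{1-[4-(benzyloxy)-3-methoxyphenyl]-2-oxoethoxy}benzaldehyde (racemic) | COc1cc(C(C=O)Oc2cc(OCc3ccccc3)ccc2C=O)ccc1OCc1ccccc1
A9 | alternative 3 | rac-(2R,3S,4S)-7-(benzyloxy)-2-[4-(benzyloxy)-3-methoxyphenyl]chromane-3,4-diol (2,3-trans-3,4-cis; one enantiomer drawn) | COc1cc([C@@H]2[C@H]([C@@H](O)c3ccc(OCc4ccccc4)cc3O2)O)ccc1OCc1ccccc1
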